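**Plan**
- The ten-membered carbocycle C1–C10 holds an allylic carbinol: C9–O sits next to alkenyl carbon C10 of the ring E-alkene C1=C10. This is the retron of an alkenyl 1,2-shift from boron onto an α-chloro boronate carbon, followed by C–B to C–O oxidation.
- Retrosynthetic cuts, in order: epoxide O at C4/C5; the three ester C–O bonds; ring bond C9–C10; C1=C10 and C4=C5 (two olefinations); C7–C11 and the carbons C7, C8, C9 (Matteson homologations on one boron atom).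
- Forward: boron carrying (S,S)-DICHED is walked C6→C7→C8→C9 while the chain C5→C1/C10 is grown from the C5 aldehyde. The C10 alkenyllithium then closes an 11-membered cyclic borate, which contracts to the ten-membered ring by expelling boron; boron becomes the C9 hydroxyl, and the epoxide ring is made last.
- Stereochemistry: C7 and C9 from the diol director; both alkene geometries from Z-type Horner–Wadsworth–Emmons reagents; C4/C5 from a Sharpless epoxidation; the side-chain centres from an Evans syn-aldol.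

Key step: step 18

Assumption: the sense of induction of (S,S)-DICHED (R-configured α-chloro boronic esters from alkylboronates) and of L-(+)-diethyl tartrate (the face that gives 2S epoxy alcohols from primary allylic alcohols) follows the established models. Atom labels C1–C15 are those of the germacrane skeleton (ring C1–C10, C11–C13 on C7, C14 on C10, C15 on C4).

**Step 1**
Reactants: 1 tert-butyl(2-iodoethoxy)dimethylsilane; 2 (1S,2S)-1,2-dicyclohexylethane-1,2-diol [(S,S)-DICHED]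
Product: 4 (4S,5S)-2-[2-(tert-butyldimethylsilyloxy)ethyl]-4,5-dicyclohexyl-1,3,2-dioxaborolane, via catechol boronate 3 (not isolated)
Conditions: B2cat2, DMF, blue LEDs, rt; then 2, Et3N, rt
Reagents that add atoms: bis(catecholato)diboron, B1(Oc2ccccc2O1)B1Oc2ccccc2O1
Why: Visible-light radical borylation of a primary alkyl iodide with bis(catecholato)diboron, then transesterification of the labile catechol ester with the diol, is an established route to alkylboronic esters, and the β-silyloxyethyl radical should not fragment.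

**Step 2**
Reactants: 4 (4S,5S)-2-[2-(tert-butyldimethylsilyloxy)ethyl]-4,5-dicyclohexyl-1,3,2-dioxaborolane
Product: 6 (4S,5S)-2-[(1R)-3-(tert-butyldimethylsilyloxy)-1-chloropropyl]-4,5-dicyclohexyl-1,3,2-dioxaborolane, via borate complex 5 (not isolated)
Conditions: CH2Cl2, n-BuLi, THF, −100 °C; then 4; ZnCl2, −100 °C → rt
Reagents that add atoms: dichloromethane, ClCCl
Why: Matteson homologation, in which the alkyl group migrates from boron with loss of the chloride selected by the C2-symmetric diol, should give the (R)-α-chloro boronic ester whose carbon becomes C7.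

**Step 3**
Reactants: 7 2,3-dibromoprop-1-ene; 8 (4-methoxyphenyl)methanol
Product: 9 1-{[(2-bromoprop-2-en-1-yl)oxy]methyl}-4-methoxybenzene
Conditions: NaH, THF, 0 °C; then 7, Bu4NI (cat.), rt
Reagents that add atoms: none
Why: Williamson etherification by SN2 at the allylic bromide, leaving the vinylic bromide untouched.

**Step 4**
Reactants: 6 (4S,5S)-2-[(1R)-3-(tert-butyldimethylsilyloxy)-1-chloropropyl]-4,5-dicyclohexyl-1,3,2-dioxaborolane; 9 1-{[(2-bromoprop-2-en-1-yl)oxy]methyl}-4-methoxybenzene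
Product: 12 (4S,5S)-2-[(3S)-5-(tert-butyldimethylsilyloxy)-2-{[(4-methoxybenzyl)oxy]methyl}pent-1-en-3-yl]-4,5-dicyclohexyl-1,3,2-dioxaborolane, via alkenyllithium 10 (not isolated), via borate complex 11 (not isolated)
Conditions: 9, t-BuLi (2.0 equiv), Et2O, −78 °C; then 6, −78 °C → rt
Reagents that add atoms: none
Why: Matteson substitution, in which the 2-lithioallyl ether adds to boron and the alkenyl group migrates to carbon with inversion and loss of chloride, should set C7 bearing the C11–C13 unit.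

**Step 5**
Reactants: 12 (4S,5S)-2-[(3S)-5-(tert-butyldimethylsilyloxy)-2-{[(4-methoxybenzyl)oxy]methyl}pent-1-en-3-yl]-4,5-dicyclohexyl-1,3,2-dioxaborolane
Product: 14 (4S,5S)-2-[(2S)-2-[2-(tert-butyldimethylsilyloxy)ethyl]-3-{[(4-methoxybenzyl)oxy]methyl}but-3-en-1-yl]-4,5-dicyclohexyl-1,3,2-dioxaborolane, via borate complex 13 (not isolated)
Conditions: BrCH2Cl, n-BuLi, THF, −78 °C → rt
Reagents that add atoms: bromochloromethane, ClCBr
Why: Matteson one-carbon homologation with (chloromethyl)lithium made in the presence of the boronic ester, in which the secondary allylic carbon migrates with retention, so C7 is untouched and boron moves to C8.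

**Step 6**
Reactants: 14 (4S,5S)-2-[(2S)-2-[2-(tert-butyldimethylsilyloxy)ethyl]-3-{[(4-methoxybenzyl)oxy]methyl}but-3-en-1-yl]-4,5-dicyclohexyl-1,3,2-dioxaborolane
Product: 15 (3S)-3-{[(4S,5S)-4,5-dicyclohexyl-1,3,2-dioxaborolan-2-yl]methyl}-4-{[(4-methoxybenzyl)oxy]methyl}pent-4-en-1-ol
Conditions: CSA (cat.), MeOH/CH2Cl2, 0 °C
Reagents that add atoms: none
Why: Acid-catalysed methanolysis of a primary TBS ether, to which the PMB ether and the hindered boronic ester should be inert.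

**Step 7**
Reactants: 15 (3S)-3-{[(4S,5S)-4,5-dicyclohexyl-1,3,2-dioxaborolan-2-yl]methyl}-4-{[(4-methoxybenzyl)oxy]methyl}pent-4-en-1-ol
Product: 16 (3S)-3-{[(4S,5S)-4,5-dicyclohexyl-1,3,2-dioxaborolan-2-yl]methyl}-4-{[(4-methoxybenzyl)oxy]methyl}pent-4-enal
Conditions: Dess–Martin periodinane, NaHCO3, CH2Cl2, 0 °C → rt
Reagents that add atoms: none
Why: Dess–Martin oxidation of a primary alcohol to the C5 aldehyde, which has no α-stereocentre to epimerise.

**Step 8**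
Reactants: 17 methyl 2-[bis(2,2,2-trifluoroethoxy)phosphoryl]acetate; 18 3-bromo-1,1-dimethoxypropane
Product: 19 methyl 2-[bis(2,2,2-trifluoroethoxy)phosphoryl]-5,5-dimethoxypentanoate (racemic)
Conditions: NaH, DMF, 0 °C; then 18, NaI (cat.), 60 °C
Reagents that add atoms: none
Why: C-alkylation of the stabilised phosphonoacetate anion by a primary bromide installs C1–C3 on the future C4.

**Step 9**
Reactants: 16 (3S)-3-{[(4S,5S)-4,5-dicyclohexyl-1,3,2-dioxaborolan-2-yl]methyl}-4-{[(4-methoxybenzyl)oxy]methyl}pent-4-enal; 19 methyl 2-[bis(2,2,2-trifluoroethoxy)phosphoryl]-5,5-dimethoxypentanoate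
Product: 20 methyl (2Z,5S)-5-{[(4S,5S)-4,5-dicyclohexyl-1,3,2-dioxaborolan-2-yl]methyl}-2-(3,3-dimethoxypropyl)-6-{[(4-methoxybenzyl)oxy]methyl}hepta-2,6-dienoate
Conditions: 19, KHMDS, 18-crown-6, THF, −78 °C; then 16
Reagents that add atoms: none
Why: Still–Gennari olefination should give the Z-enoate under kinetic control, placing the ester carbon C15 cis to C6 as the later trans-epoxide requires.

**Step 10**
Reactants: 20 methyl (2Z,5S)-5-{[(4S,5S)-4,5-dicyclohexyl-1,3,2-dioxaborolan-2-yl]methyl}-2-(3,3-dimethoxypropyl)-6-{[(4-methoxybenzyl)oxy]methyl}hepta-2,6-dienoate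
Product: 21 (2Z,5S)-5-{[(4S,5S)-4,5-dicyclohexyl-1,3,2-dioxaborolan-2-yl]methyl}-2-(3,3-dimethoxypropyl)-6-{[(4-methoxybenzyl)oxy]methyl}hepta-2,6-dien-1-ol
Conditions: DIBAL-H, CH2Cl2, −78 °C
Reagents that add atoms: none
Why: 1,2-Reduction of the enoate to the C15 allylic alcohol by DIBAL-H, which should spare the acetal and the boronic ester at −78 °C.

**Step 11**
Reactants: 21 (2Z,5S)-5-{[(4S,5S)-4,5-dicyclohexyl-1,3,2-dioxaborolan-2-yl]methyl}-2-(3,3-dimethoxypropyl)-6-{[(4-methoxybenzyl)oxy]methyl}hepta-2,6-dien-1-ol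
Product: 22 tert-butyldiphenylsilyl ether of 21
Conditions: TBDPSCl, imidazole, DMF, 0 °C → rt
Reagents that add atoms: tert-butyl(chloro)diphenylsilane, CC(C)(C)[Si](Cl)(c1ccccc1)c1ccccc1
Why: Standard silylation of a primary alcohol gives the robust C15 ether that is removed last.

**Step 12**
Reactants: 22 tert-butyldiphenylsilyl ether of 21
Product: 23 (4Z,7S)-4-{[(tert-butyldiphenylsilyl)oxy]methyl}-7-{[(4S,5S)-4,5-dicyclohexyl-1,3,2-dioxaborolan-2-yl]methyl}-8-{[(4-methoxybenzyl)oxy]methyl}nona-4,8-dienal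
Conditions: AcOH/THF/H2O, 40 °C
Reagents that add atoms: water, O
Why: Mild hydrolysis of the dimethyl acetal frees the C1 aldehyde, under which TBDPS, PMB and the boronic ester should survive.

**Step 13**
Reactants: 17 methyl 2-[bis(2,2,2-trifluoroethoxy)phosphoryl]acetate
Product: 24 methyl 2-[bis(2,2,2-trifluoroethoxy)phosphoryl]-2-bromoacetate
Conditions: NaH, THF, 0 °C; then Br2 (1.0 equiv), −78 °C
Reagents that add atoms: bromine, BrBr
Why: Electrophilic bromination of the sodium phosphonoacetate enolate gives the α-bromo phosphonate.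

**Step 14**
Reactants: 23 (4Z,7S)-4-{[(tert-butyldiphenylsilyl)oxy]methyl}-7-{[(4S,5S)-4,5-dicyclohexyl-1,3,2-dioxaborolan-2-yl]methyl}-8-{[(4-methoxybenzyl)oxy]methyl}nona-4,8-dienal; 24 methyl 2-[bis(2,2,2-trifluoroethoxy)phosphoryl]-2-bromoacetate
Product: 25 methyl (2E,6Z,9S)-2-bromo-6-{[(tert-butyldiphenylsilyl)oxy]methyl}-9-{[(4S,5S)-4,5-dicyclohexyl-1,3,2-dioxaborolan-2-yl]methyl}-10-{[(4-methoxybenzyl)oxy]methyl}undeca-2,6,10-trienoate
Conditions: 24, t-BuOK, 18-crown-6, THF, −78 °C; then 23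
Reagents that add atoms: none
Why: Horner–Wadsworth–Emmons olefination with the bis(trifluoroethyl) bromophosphonoacetate should give the (E)-α-bromoacrylate, with Br trans and the ester carbon C14 cis to C2, the geometry the E-C1=C10 alkene needs.

**Step 15**
Reactants: 25 methyl (2E,6Z,9S)-2-bromo-6-{[(tert-butyldiphenylsilyl)oxy]methyl}-9-{[(4S,5S)-4,5-dicyclohexyl-1,3,2-dioxaborolan-2-yl]methyl}-10-{[(4-methoxybenzyl)oxy]methyl}undeca-2,6,10-trienoate
Product: 26 (2E,6Z,9S)-2-bromo-6-{[(tert-butyldiphenylsilyl)oxy]methyl}-9-{[(4S,5S)-4,5-dicyclohexyl-1,3,2-dioxaborolan-2-yl]methyl}-10-{[(4-methoxybenzyl)oxy]methyl}undeca-2,6,10-trien-1-ol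
Conditions: DIBAL-H, CH2Cl2, −78 °C
Reagents that add atoms: none
Why: DIBAL-H reduces the enoate to the C14 allylic alcohol and should leave the alkenyl bromide intact.

**Step 16**
Reactants: 26 (2E,6Z,9S)-2-bromo-6-{[(tert-butyldiphenylsilyl)oxy]methyl}-9-{[(4S,5S)-4,5-dicyclohexyl-1,3,2-dioxaborolan-2-yl]methyl}-10-{[(4-methoxybenzyl)oxy]methyl}undeca-2,6,10-trien-1-ol
Product: 27 tert-butyldimethylsilyl ether of 26
Conditions: TBSCl, imidazole, DMF, 0 °C → rt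
Reagents that add atoms: tert-butyl(chloro)dimethylsilane, CC(C)(C)[Si](C)(C)Cl
Why: Silylation gives a C14 ether that is a poor β-leaving group next to the later alkenyllithium and can be removed selectively beside TBDPS.

**Step 17**
Reactants: 27 tert-butyldimethylsilyl ether of 26
Product: 29 (4S,5S)-2-[(1R,3R,5Z,9E)-10-bromo-11-(tert-butyldimethylsilyloxy)-6-{[(tert-butyldiphenylsilyl)oxy]methyl}-1-chloro-3-{3-[(4-methoxybenzyl)oxy]prop-1-en-2-yl}undeca-5,9-dien-1-yl]-4,5-dicyclohexyl-1,3,2-dioxaborolane, via borate complex 28 (not isolated)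
Conditions: CH2Cl2, n-BuLi, THF, −100 °C; then 27; ZnCl2, −100 °C → rt
Reagents that add atoms: dichloromethane, ClCCl
Why: A second Matteson homologation under control of the same diol should give the (R)-α-chloro boronic ester at C9, and preformed (dichloromethyl)lithium should not touch the alkenyl bromide.

**Step 18**
Reactants: 29 (4S,5S)-2-[(1R,3R,5Z,9E)-10-bromo-11-(tert-butyldimethylsilyloxy)-6-{[(tert-butyldiphenylsilyl)oxy]methyl}-1-chloro-3-{3-[(4-methoxybenzyl)oxy]prop-1-en-2-yl}undeca-5,9-dien-1-yl]-4,5-dicyclohexyl-1,3,2-dioxaborolane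
Product: 33 (1S,2E,6Z,9R)-2-{[(tert-butyldimethylsilyl)oxy]methyl}-6-{[(tert-butyldiphenylsilyl)oxy]methyl}-9-{3-[(4-methoxybenzyl)oxy]prop-1-en-2-yl}cyclodeca-2,6-dien-1-ol, via alkenyllithium 30 (not isolated), via 11-membered cyclic borate 31 (not isolated), via cyclic allylic boronic ester 32 (not isolated)
Conditions: t-BuLi (2.05 equiv, dropwise), THF/Et2O/pentane, −100 °C, 2 mM; −100 °C → rt; then NaOH, 30% H2O2, 0 °C
Reagents that add atoms: hydrogen peroxide, OO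
Why: Proposed new method: Br–Li exchange at C10 (expected to outrun addition of t-BuLi to boron, as in in-situ-quench borylations) gives alkenyllithium 30, which adds to the tethered boronic ester to close the 11-membered cyclic borate 31 (ring C7–C8–C9–B–C10–C1–C2–C3–C4–C5–C6); on warming, C10 migrates from boron to C9 anti to the departing chloride, so boron leaves the ring and the ten-membered carbocycle 32 forms by a one-atom ring contraction, after which peroxide turns C–B into C–O. The closest known reactions are the Matteson substitution of α-chloro boronic esters by alkenyl-metal reagents and the 1,2-metallate ring contractions of small cyclic alkenyl boronate complexes; a medium-ring closure through an intramolecular borate has not been described. The 11-membered ring is closed by C(sp2)–B bond formation, which is fast and irreversible at −100 °C, and the ten-membered ring arises from it by a stereospecific 1,2-shift. C9 is set by the (R)-chloride of 29 (inversion in the shift, retention in the oxidation), hence by the diol director, and the alkenyl group migrates with retention, so the E geometry of C1=C10 from step 14 is carried into the ring. The step needs intramolecular borate formation to outrun oligomerisation and attack of t-BuLi on boron, which high dilution, low temperature and the speed of the exchange should secure. It also needs the C14 silyloxy group to stay on the 2-lithioallyl unit, which its poor leaving-group ability at −100 °C should secure.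

**Step 19**
Reactants: 33 (1S,2E,6Z,9R)-2-{[(tert-butyldimethylsilyl)oxy]methyl}-6-{[(tert-butyldiphenylsilyl)oxy]methyl}-9-{3-[(4-methoxybenzyl)oxy]prop-1-en-2-yl}cyclodeca-2,6-dien-1-ol
Product: 34 (1S,2E,6Z,9R)-2-{[(tert-butyldimethylsilyl)oxy]methyl}-6-{[(tert-butyldiphenylsilyl)oxy]methyl}-9-{3-[(4-methoxybenzyl)oxy]prop-1-en-2-yl}cyclodeca-2,6-dien-1-yl (2E)-2-methylbut-2-enoate
Conditions: tigloyl chloride, Et3N, DMAP, CH2Cl2, 0 °C → rt
Reagents that add atoms: (2E)-2-methylbut-2-enoyl chloride, C/C=C(\C)C(=O)Cl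
Why: DMAP-catalysed acylation of the only free hydroxyl (C9) with the configurationally stable E acid chloride.

**Step 20**
Reactants: 34 (1S,2E,6Z,9R)-2-{[(tert-butyldimethylsilyl)oxy]methyl}-6-{[(tert-butyldiphenylsilyl)oxy]methyl}-9-{3-[(4-methoxybenzyl)oxy]prop-1-en-2-yl}cyclodeca-2,6-dien-1-yl (2E)-2-methylbut-2-enoate
Product: 35 (1S,2E,6Z,9R)-6-{[(tert-butyldiphenylsilyl)oxy]methyl}-2-(hydroxymethyl)-9-{3-[(4-methoxybenzyl)oxy]prop-1-en-2-yl}cyclodeca-2,6-dien-1-yl (2E)-2-methylbut-2-enoate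
Conditions: HF·pyridine, pyridine, THF, 0 °C
Reagents that add atoms: none
Why: Buffered fluoride should cleave the primary TBS ether at C14 much faster than the primary TBDPS ether at C15, without acid that could trigger transannular cyclisation.

**Step 21**
Reactants: 36 (4R)-4-benzyl-3-propanoyl-1,3-oxazolidin-2-one; 37 acetaldehyde
Product: 38 (4R)-4-benzyl-3-[(2R,3S)-3-hydroxy-2-methylbutanoyl]-1,3-oxazolidin-2-one
Conditions: Bu2BOTf, i-Pr2NEt, CH2Cl2, −78 → 0 °C; 37, −78 °C; then pH 7 buffer, MeOH, 30% H2O2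
Reagents that add atoms: none
Why: Evans syn-aldol through the Z boron enolate and a chair transition state, the (R)-auxiliary setting the 2R,3S configuration.

**Step 22**
Reactants: 38 (4R)-4-benzyl-3-[(2R,3S)-3-hydroxy-2-methylbutanoyl]-1,3-oxazolidin-2-one
Product: 39 (4R)-4-benzyl-3-[(2R,3S)-3-(tert-butyldimethylsilyloxy)-2-methylbutanoyl]-1,3-oxazolidin-2-one
Conditions: TBSOTf, 2,6-lutidine, CH2Cl2, 0 °C
Reagents that add atoms: tert-butyldimethylsilyl triflate, CC(C)(C)[Si](C)(C)OS(=O)(=O)C(F)(F)F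
Why: Silylation of the secondary alcohol blocks retro-aldol and self-acylation.

**Step 23**
Reactants: 39 (4R)-4-benzyl-3-[(2R,3S)-3-(tert-butyldimethylsilyloxy)-2-methylbutanoyl]-1,3-oxazolidin-2-one
Product: 40 (2R,3S)-3-(tert-butyldimethylsilyloxy)-2-methylbutanoic acid
Conditions: LiOH, 30% H2O2, THF/H2O, 0 °C; Na2SO3; then 1 M HCl
Reagents that add atoms: hydrogen peroxide (as LiOOH), OO
Why: Lithium hydroperoxide attacks the exocyclic carbonyl selectively and cleaves the auxiliary without epimerising C2.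

**Step 24**
Reactants: 35 (1S,2E,6Z,9R)-6-{[(tert-butyldiphenylsilyl)oxy]methyl}-2-(hydroxymethyl)-9-{3-[(4-methoxybenzyl)oxy]prop-1-en-2-yl}cyclodeca-2,6-dien-1-yl (2E)-2-methylbut-2-enoate; 40 (2R,3S)-3-(tert-butyldimethylsilyloxy)-2-methylbutanoic acid
Product: 41 (1S,2E,6Z,9R)-2-({[(2R,3S)-3-(tert-butyldimethylsilyloxy)-2-methylbutanoyl]oxy}methyl)-6-{[(tert-butyldiphenylsilyl)oxy]methyl}-9-{3-[(4-methoxybenzyl)oxy]prop-1-en-2-yl}cyclodeca-2,6-dien-1-yl (2E)-2-methylbut-2-enoate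
Conditions: DCC, DMAP (cat.), CH2Cl2, 0 °C → rt
Reagents that add atoms: none
Why: Steglich esterification of the unhindered primary allylic alcohol at C14 should be fast enough to avoid epimerisation of the α-centre of the acid.

**Step 25**
Reactants: 41 (1S,2E,6Z,9R)-2-({[(2R,3S)-3-(tert-butyldimethylsilyloxy)-2-methylbutanoyl]oxy}methyl)-6-{[(tert-butyldiphenylsilyl)oxy]methyl}-9-{3-[(4-methoxybenzyl)oxy]prop-1-en-2-yl}cyclodeca-2,6-dien-1-yl (2E)-2-methylbut-2-enoate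
Product: 42 (1S,2E,6Z,9R)-2-({[(2R,3S)-3-(tert-butyldimethylsilyloxy)-2-methylbutanoyl]oxy}methyl)-6-{[(tert-butyldiphenylsilyl)oxy]methyl}-9-(3-hydroxyprop-1-en-2-yl)cyclodeca-2,6-dien-1-yl (2E)-2-methylbut-2-enoate
Conditions: DDQ, CH2Cl2/pH 7 buffer, 0 °C
Reagents that add atoms: none
Why: Oxidative cleavage of the PMB ether by DDQ frees C12–OH without touching esters, silyl ethers or the alkenes.

**Step 26**
Reactants: 42 (1S,2E,6Z,9R)-2-({[(2R,3S)-3-(tert-butyldimethylsilyloxy)-2-methylbutanoyl]oxy}methyl)-6-{[(tert-butyldiphenylsilyl)oxy]methyl}-9-(3-hydroxyprop-1-en-2-yl)cyclodeca-2,6-dien-1-yl (2E)-2-methylbut-2-enoate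
Product: 43 (1S,2E,6Z,9R)-9-[3-(acetyloxy)prop-1-en-2-yl]-2-({[(2R,3S)-3-(tert-butyldimethylsilyloxy)-2-methylbutanoyl]oxy}methyl)-6-{[(tert-butyldiphenylsilyl)oxy]methyl}cyclodeca-2,6-dien-1-yl (2E)-2-methylbut-2-enoate
Conditions: Ac2O, pyridine, DMAP (cat.), CH2Cl2, 0 °C
Reagents that add atoms: acetic anhydride, CC(=O)OC(C)=O
Why: Routine acetylation of the only free hydroxyl.

**Step 27**
Reactants: 43 (1S,2E,6Z,9R)-9-[3-(acetyloxy)prop-1-en-2-yl]-2-({[(2R,3S)-3-(tert-butyldimethylsilyloxy)-2-methylbutanoyl]oxy}methyl)-6-{[(tert-butyldiphenylsilyl)oxy]methyl}cyclodeca-2,6-dien-1-yl (2E)-2-methylbut-2-enoate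
Product: 44 (1S,2E,6Z,9R)-9-[3-(acetyloxy)prop-1-en-2-yl]-6-(hydroxymethyl)-2-({[(2R,3S)-3-hydroxy-2-methylbutanoyl]oxy}methyl)cyclodeca-2,6-dien-1-yl (2E)-2-methylbut-2-enoate
Conditions: HF·pyridine (excess), pyridine, THF, 0 °C → rt
Reagents that add atoms: none
Why: Prolonged buffered HF·pyridine removes both remaining silyl ethers under non-basic conditions, which should avoid acyl migration among the three esters.

**Step 28**
Reactants: 44 (1S,2E,6Z,9R)-9-[3-(acetyloxy)prop-1-en-2-yl]-6-(hydroxymethyl)-2-({[(2R,3S)-3-hydroxy-2-methylbutanoyl]oxy}methyl)cyclodeca-2,6-dien-1-yl (2E)-2-methylbut-2-enoate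
Product: 45 target CNP0316239.1 (4S,5R-epoxide)
Conditions: Ti(Oi-Pr)4, L-(+)-diethyl tartrate, t-BuOOH, 4 Å MS, CH2Cl2, −20 °C
Reagents that add atoms: tert-butyl hydroperoxide, CC(C)(C)OO
Why: Sharpless asymmetric epoxidation is directed by the C15 allylic alcohol to C4=C5 only, and the tartrate selects the face that gives the 4S,5R epoxide.

**Compound list**
1 | tert-butyl(2-iodoethoxy)dimethylsilane | CC(C)(C)[Si](C)(C)OCCI | starting material
2 | (1S,2S)-1,2-dicyclohexylethane-1,2-diol, (S,S)-DICHED | O[C@@H](C1CCCCC1)[C@@H](O)C1CCCCC1 | starting material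
3 | 2-[2-(tert-butyldimethylsilyloxy)ethyl]-1,3,2-benzodioxaborole | CC(C)(C)[Si](C)(C)OCCB1Oc2ccccc2O1 | intermediate
4 | (4S,5S)-2-[2-(tert-butyldimethylsilyloxy)ethyl]-4,5-dicyclohexyl-1,3,2-dioxaborolane | CC(C)(C)[Si](C)(C)OCCB1O[C@@H](C2CCCCC2)[C@H](C2CCCCC2)O1 | intermediate
5 | lithium (dichloromethyl)borate complex of 4 | [Li+].CC(C)(C)[Si](C)(C)OCC[B-]1(C(Cl)Cl)O[C@@H](C2CCCCC2)[C@H](C2CCCCC2)O1 | intermediate
6 | (4S,5S)-2-[(1R)-3-(tert-butyldimethylsilyloxy)-1-chloropropyl]-4,5-dicyclohexyl-1,3,2-dioxaborolane | CC(C)(C)[Si](C)(C)OCC[C@H](Cl)B1O[C@@H](C2CCCCC2)[C@H](C2CCCCC2)O1 | intermediate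
7 | 2,3-dibromoprop-1-ene | C=C(Br)CBr | starting material
8 | (4-methoxyphenyl)methanol | COc1ccc(CO)cc1 | starting material
9 | 1-{[(2-bromoprop-2-en-1-yl)oxy]methyl}-4-methoxybenzene | C=C(Br)COCc1ccc(OC)cc1 | intermediate
10 | {3-[(4-methoxybenzyl)oxy]prop-1-en-2-yl}lithium | [Li]C(=C)COCc1ccc(OC)cc1 | intermediate
11 | lithium alkenyl(1-chloroalkyl)borate complex from 6 and 10 | [Li+].C=C(COCc1ccc(OC)cc1)[B-]1([C@@H](Cl)CCO[Si](C)(C)C(C)(C)C)O[C@@H](C2CCCCC2)[C@H](C2CCCCC2)O1 | intermediate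
12 | (4S,5S)-2-[(3S)-5-(tert-butyldimethylsilyloxy)-2-{[(4-methoxybenzyl)oxy]methyl}pent-1-en-3-yl]-4,5-dicyclohexyl-1,3,2-dioxaborolane | C=C(COCc1ccc(OC)cc1)[C@H](CCO[Si](C)(C)C(C)(C)C)B1O[C@@H](C2CCCCC2)[C@H](C2CCCCC2)O1 | intermediate
13 | lithium (chloromethyl)borate complex of 12 | [Li+].C=C(COCc1ccc(OC)cc1)[C@H](CCO[Si](C)(C)C(C)(C)C)[B-]1(CCl)O[C@@H](C2CCCCC2)[C@H](C2CCCCC2)O1 | intermediate
14 | (4S,5S)-2-[(2S)-2-[2-(tert-butyldimethylsilyloxy)ethyl]-3-{[(4-methoxybenzyl)oxy]methyl}but-3-en-1-yl]-4,5-dicyclohexyl-1,3,2-dioxaborolane | C=C(COCc1ccc(OC)cc1)[C@H](CCO[Si](C)(C)C(C)(C)C)CB1O[C@@H](C2CCCCC2)[C@H](C2CCCCC2)O1 | intermediate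
15 | (3S)-3-{[(4S,5S)-4,5-dicyclohexyl-1,3,2-dioxaborolan-2-yl]methyl}-4-{[(4-methoxybenzyl)oxy]methyl}pent-4-en-1-ol | C=C(COCc1ccc(OC)cc1)[C@H](CCO)CB1O[C@@H](C2CCCCC2)[C@H](C2CCCCC2)O1 | intermediate
16 | (3S)-3-{[(4S,5S)-4,5-dicyclohexyl-1,3,2-dioxaborolan-2-yl]methyl}-4-{[(4-methoxybenzyl)oxy]methyl}pent-4-enal | C=C(COCc1ccc(OC)cc1)[C@H](CC=O)CB1O[C@@H](C2CCCCC2)[C@H](C2CCCCC2)O1 | intermediate
17 | methyl 2-[bis(2,2,2-trifluoroethoxy)phosphoryl]acetate | COC(=O)CP(=O)(OCC(F)(F)F)OCC(F)(F)F | starting material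
18 | 3-bromo-1,1-dimethoxypropane | COC(CCBr)OC | starting material
19 | methyl 2-[bis(2,2,2-trifluoroethoxy)phosphoryl]-5,5-dimethoxypentanoate (racemic) | COC(=O)C(CCC(OC)OC)P(=O)(OCC(F)(F)F)OCC(F)(F)F | intermediate
20 | methyl (2Z,5S)-5-{[(4S,5S)-4,5-dicyclohexyl-1,3,2-dioxaborolan-2-yl]methyl}-2-(3,3-dimethoxypropyl)-6-{[(4-methoxybenzyl)oxy]methyl}hepta-2,6-dienoate | C=C(COCc1ccc(OC)cc1)[C@H](C/C=C(\C(=O)OC)CCC(OC)OC)CB1O[C@@H](C2CCCCC2)[C@H](C2CCCCC2)O1 | intermediate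
21 | (2Z,5S)-5-{[(4S,5S)-4,5-dicyclohexyl-1,3,2-dioxaborolan-2-yl]methyl}-2-(3,3-dimethoxypropyl)-6-{[(4-methoxybenzyl)oxy]methyl}hepta-2,6-dien-1-ol | C=C(COCc1ccc(OC)cc1)[C@H](C/C=C(\CO)CCC(OC)OC)CB1O[C@@H](C2CCCCC2)[C@H](C2CCCCC2)O1 | intermediate
22 | tert-butyldiphenylsilyl ether of 21 | C=C(COCc1ccc(OC)cc1)[C@H](C/C=C(\CO[Si](c1ccccc1)(c1ccccc1)C(C)(C)C)CCC(OC)OC)CB1O[C@@H](C2CCCCC2)[C@H](C2CCCCC2)O1 | intermediate
23 | (4Z,7S)-4-{[(tert-butyldiphenylsilyl)oxy]methyl}-7-{[(4S,5S)-4,5-dicyclohexyl-1,3,2-dioxaborolan-2-yl]methyl}-8-{[(4-methoxybenzyl)oxy]methyl}nona-4,8-dienal | C=C(COCc1ccc(OC)cc1)[C@H](C/C=C(\CO[Si](c1ccccc1)(c1ccccc1)C(C)(C)C)CCC=O)CB1O[C@@H](C2CCCCC2)[C@H](C2CCCCC2)O1 | intermediate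
24 | methyl 2-[bis(2,2,2-trifluoroethoxy)phosphoryl]-2-bromoacetate | COC(=O)C(Br)P(=O)(OCC(F)(F)F)OCC(F)(F)F | intermediate
25 | methyl (2E,6Z,9S)-2-bromo-6-{[(tert-butyldiphenylsilyl)oxy]methyl}-9-{[(4S,5S)-4,5-dicyclohexyl-1,3,2-dioxaborolan-2-yl]methyl}-10-{[(4-methoxybenzyl)oxy]methyl}undeca-2,6,10-trienoate | C=C(COCc1ccc(OC)cc1)[C@H](C/C=C(\CO[Si](c1ccccc1)(c1ccccc1)C(C)(C)C)CC/C=C(/Br)C(=O)OC)CB1O[C@@H](C2CCCCC2)[C@H](C2CCCCC2)O1 | intermediate
26 | (2E,6Z,9S)-2-bromo-6-{[(tert-butyldiphenylsilyl)oxy]methyl}-9-{[(4S,5S)-4,5-dicyclohexyl-1,3,2-dioxaborolan-2-yl]methyl}-10-{[(4-methoxybenzyl)oxy]methyl}undeca-2,6,10-trien-1-ol | C=C(COCc1ccc(OC)cc1)[C@H](C/C=C(\CO[Si](c1ccccc1)(c1ccccc1)C(C)(C)C)CC/C=C(/Br)CO)CB1O[C@@H](C2CCCCC2)[C@H](C2CCCCC2)O1 | intermediate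
27 | tert-butyldimethylsilyl ether of 26 | C=C(COCc1ccc(OC)cc1)[C@H](C/C=C(\CO[Si](c1ccccc1)(c1ccccc1)C(C)(C)C)CC/C=C(/Br)CO[Si](C)(C)C(C)(C)C)CB1O[C@@H](C2CCCCC2)[C@H](C2CCCCC2)O1 | intermediate
28 | lithium (dichloromethyl)borate complex of 27 | [Li+].C=C(COCc1ccc(OC)cc1)[C@H](C/C=C(\CO[Si](c1ccccc1)(c1ccccc1)C(C)(C)C)CC/C=C(/Br)CO[Si](C)(C)C(C)(C)C)C[B-]1(C(Cl)Cl)O[C@@H](C2CCCCC2)[C@H](C2CCCCC2)O1 | intermediate
29 | (4S,5S)-2-[(1R,3R,5Z,9E)-10-bromo-11-(tert-butyldimethylsilyloxy)-6-{[(tert-butyldiphenylsilyl)oxy]methyl}-1-chloro-3-{3-[(4-methoxybenzyl)oxy]prop-1-en-2-yl}undeca-5,9-dien-1-yl]-4,5-dicyclohexyl-1,3,2-dioxaborolane | C=C(COCc1ccc(OC)cc1)[C@H](C/C=C(\CO[Si](c1ccccc1)(c1ccccc1)C(C)(C)C)CC/C=C(/Br)CO[Si](C)(C)C(C)(C)C)C[C@H](Cl)B1O[C@@H](C2CCCCC2)[C@H](C2CCCCC2)O1 | intermediate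
30 | C10 alkenyllithium from 29 (Li in place of Br) | C=C(COCc1ccc(OC)cc1)[C@H](C/C=C(\CO[Si](c1ccccc1)(c1ccccc1)C(C)(C)C)CC/C=C(/[Li])CO[Si](C)(C)C(C)(C)C)C[C@H](Cl)B1O[C@@H](C2CCCCC2)[C@H](C2CCCCC2)O1 | intermediate
31 | lithium spiro-borate with the 11-membered ring C7–C8–C9(Cl)–B–C10=C1–C2–C3–C4=C5–C6 | [Li+].C=C(COCc1ccc(OC)cc1)[C@H]1C[C@H](Cl)[B-]2(O[C@@H](C3CCCCC3)[C@H](C3CCCCC3)O2)/C(CO[Si](C)(C)C(C)(C)C)=C/CC/C(CO[Si](c2ccccc2)(c2ccccc2)C(C)(C)C)=C/C1 | intermediate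
32 | ten-membered ring allylic boronic ester (C9–B, DICHED ester; ring geometry as in 33) | C=C(COCc1ccc(OC)cc1)[C@H]1C[C@H](B2O[C@@H](C3CCCCC3)[C@H](C3CCCCC3)O2)/C(CO[Si](C)(C)C(C)(C)C)=C/CC/C(CO[Si](c2ccccc2)(c2ccccc2)C(C)(C)C)=C/C1 | intermediate
33 | (1S,2E,6Z,9R)-2-{[(tert-butyldimethylsilyl)oxy]methyl}-6-{[(tert-butyldiphenylsilyl)oxy]methyl}-9-{3-[(4-methoxybenzyl)oxy]prop-1-en-2-yl}cyclodeca-2,6-dien-1-ol | C=C(COCc1ccc(OC)cc1)[C@H]1C[C@H](O)/C(CO[Si](C)(C)C(C)(C)C)=C/CC/C(CO[Si](c2ccccc2)(c2ccccc2)C(C)(C)C)=C/C1 | intermediate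
34 | (2E)-2-methylbut-2-enoate (tiglate) of 33 at C9–O | C=C(COCc1ccc(OC)cc1)[C@H]1C[C@H](OC(=O)/C(C)=C/C)/C(CO[Si](C)(C)C(C)(C)C)=C/CC/C(CO[Si](c2ccccc2)(c2ccccc2)C(C)(C)C)=C/C1 | intermediate
35 | (1S,2E,6Z,9R)-6-{[(tert-butyldiphenylsilyl)oxy]methyl}-2-(hydroxymethyl)-9-{3-[(4-methoxybenzyl)oxy]prop-1-en-2-yl}cyclodeca-2,6-dien-1-yl (2E)-2-methylbut-2-enoate | C=C(COCc1ccc(OC)cc1)[C@H]1C[C@H](OC(=O)/C(C)=C/C)/C(CO)=C/CC/C(CO[Si](c2ccccc2)(c2ccccc2)C(C)(C)C)=C/C1 | intermediate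
36 | (4R)-4-benzyl-3-propanoyl-1,3-oxazolidin-2-one | CCC(=O)N1[C@H](Cc2ccccc2)COC1=O | starting material
37 | acetaldehyde | CC=O | starting material
38 | (4R)-4-benzyl-3-[(2R,3S)-3-hydroxy-2-methylbutanoyl]-1,3-oxazolidin-2-one | C[C@H](O)[C@@H](C)C(=O)N1[C@H](Cc2ccccc2)COC1=O | intermediate
39 | (4R)-4-benzyl-3-[(2R,3S)-3-(tert-butyldimethylsilyloxy)-2-methylbutanoyl]-1,3-oxazolidin-2-one | C[C@H](O[Si](C)(C)C(C)(C)C)[C@@H](C)C(=O)N1[C@H](Cc2ccccc2)COC1=O | intermediate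
40 | (2R,3S)-3-(tert-butyldimethylsilyloxy)-2-methylbutanoic acid | C[C@H](O[Si](C)(C)C(C)(C)C)[C@@H](C)C(=O)O | intermediate
41 | C14 ester of 35 with acid 40 | C=C(COCc1ccc(OC)cc1)[C@H]1C[C@H](OC(=O)/C(C)=C/C)/C(COC(=O)[C@H](C)[C@H](C)O[Si](C)(C)C(C)(C)C)=C/CC/C(CO[Si](c2ccccc2)(c2ccccc2)C(C)(C)C)=C/C1 | intermediate
42 | C12 alcohol (PMB removed from 41) | C=C(CO)[C@H]1C[C@H](OC(=O)/C(C)=C/C)/C(COC(=O)[C@H](C)[C@H](C)O[Si](C)(C)C(C)(C)C)=C/CC/C(CO[Si](c2ccccc2)(c2ccccc2)C(C)(C)C)=C/C1 | intermediate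
43 | C12 acetate of 42 | C=C(COC(C)=O)[C@H]1C[C@H](OC(=O)/C(C)=C/C)/C(COC(=O)[C@H](C)[C@H](C)O[Si](C)(C)C(C)(C)C)=C/CC/C(CO[Si](c2ccccc2)(c2ccccc2)C(C)(C)C)=C/C1 | intermediate
44 | (1S,2E,6Z,9R)-9-[3-(acetyloxy)prop-1-en-2-yl]-6-(hydroxymethyl)-2-({[(2R,3S)-3-hydroxy-2-methylbutanoyl]oxy}methyl)cyclodeca-2,6-dien-1-yl (2E)-2-methylbut-2-enoate | C=C(COC(C)=O)[C@H]1C[C@H](OC(=O)/C(C)=C/C)/C(COC(=O)[C@H](C)[C@H](C)O)=C/CC/C(CO)=C/C1 | intermediate
45 | CNP0316239.1 (4S,5R-epoxide of 44) | C=C(COC(C)=O)[C@H]1C[C@H](OC(=O)/C(C)=C/C)/C(COC(=O)[C@H](C)[C@H](C)O)=C/CC[C@@]2(CO)O[C@@H]2C1 | target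

**Totals**
Total steps: 28. Longest linear sequence: 22 steps (1, 2, 4–7, 9–12, 14–20, 24–28).

**Steps most likely to fail**

1. Step 18 (proposed new method). What may go wrong: t-BuLi adds to boron before Br–Li exchange; intermolecular borate formation gives oligomers; or the 2-lithioallyl silyl ether eliminates to an allene. Fallback from 29, by known chemistry: buffered oxidation of the α-chloro boronic ester (H2O2, NaHCO3, THF/H2O) would give the C9 aldehyde (3R,5Z,9E)-10-bromo-11-(tert-butyldimethylsilyloxy)-6-{[(tert-butyldiphenylsilyl)oxy]methyl}-3-{3-[(4-methoxybenzyl)oxy]prop-1-en-2-yl}undeca-5,9-dienal F1. An intramolecular Nozaki–Hiyama–Kishi reaction (CrCl2, cat. NiCl2, DMSO/THF, high dilution) would close the ten-membered ring directly to the C9-epimeric ring alcohols F2. Dess–Martin oxidation to the ring enone F3, then a Corey–Bakshi–Shibata reduction with the catalyst enantiomer that delivers the 9S carbinol, comes back to the route at 33.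

2. Step 4. What may go wrong: β-elimination of the 2-lithioallyl ether before it reaches boron, or 1,3-boron shift in the α-branched allylic boronic ester 12; the β-silyloxy boronate of step 2 carries a related elimination risk. Fallback from 9, setting C7 by asymmetric catalysis instead: Br–Li exchange and trapping with 2-isopropoxy-4,4,5,5-tetramethyl-1,3,2-dioxaborolane would give 2-{3-[(4-methoxybenzyl)oxy]prop-1-en-2-yl}-4,4,5,5-tetramethyl-1,3,2-dioxaborolane F4. Rhodium(I)/BINAP-catalysed conjugate addition to furan-2(5H)-one (ligand enantiomer chosen for the 4S lactone) would give (4S)-4-{3-[(4-methoxybenzyl)oxy]prop-1-en-2-yl}dihydrofuran-2(3H)-one F5. Opening with MeNH(OMe)·HCl/Me3Al would give (3S)-3-(hydroxymethyl)-N-methoxy-4-{[(4-methoxybenzyl)oxy]methyl}-N-methylpent-4-enamide F6, and iodination (I2, PPh3, imidazole) the iodide (3S)-3-(iodomethyl)-N-methoxy-4-{[(4-methoxybenzyl)oxy]methyl}-N-methylpent-4-enamide F7. Borylation as in step 1 (B2cat2, blue light; then 2, Et3N) would give the boronic ester Weinreb amide F8, and DIBAL-H at −78 °C comes back to the route at aldehyde 16.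

3. Step 9. What may go wrong: erosion of Z-selectivity with the α-branched phosphonate and β-branched aldehyde. Fallback from 16, fixing C4=C5 by cross-coupling instead: olefination with 24 (t-BuOK, 18-crown-6, THF, −78 °C) would give methyl (2E,5S)-2-bromo-5-{[(4S,5S)-4,5-dicyclohexyl-1,3,2-dioxaborolan-2-yl]methyl}-6-{[(4-methoxybenzyl)oxy]methyl}hepta-2,6-dienoate F9. DIBAL-H would give the bromo allylic alcohol F10 and TBDPSCl/imidazole its silyl ether F11. A B-alkyl Suzuki–Miyaura coupling (Pd(dppf)Cl2, AsPh3, Cs2CO3, DMF/THF/H2O) with 9-(3,3-dimethoxypropyl)-9-borabicyclo[3.3.1]nonane F12, made from 3,3-dimethoxyprop-1-ene and 9-BBN-H, would replace bromine with retention and come back to the route at 22.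

**Further compounds**
F1 | step 18 | (3R,5Z,9E)-10-bromo-11-(tert-butyldimethylsilyloxy)-6-{[(tert-butyldiphenylsilyl)oxy]methyl}-3-{3-[(4-methoxybenzyl)oxy]prop-1-en-2-yl}undeca-5,9-dienal | C=C(COCc1ccc(OC)cc1)[C@H](C/C=C(\CO[Si](c1ccccc1)(c1ccccc1)C(C)(C)C)CC/C=C(/Br)CO[Si](C)(C)C(C)(C)C)CC=O
F2 | step 18 | ring alcohol 33 as the mixture of C9 epimers | C=C(COCc1ccc(OC)cc1)[C@H]1CC(O)/C(CO[Si](C)(C)C(C)(C)C)=C/CC/C(CO[Si](c2ccccc2)(c2ccccc2)C(C)(C)C)=C/C1
F3 | step 18 | ring enone (C9 ketone) | C=C(COCc1ccc(OC)cc1)[C@H]1CC(=O)/C(CO[Si](C)(C)C(C)(C)C)=C/CC/C(CO[Si](c2ccccc2)(c2ccccc2)C(C)(C)C)=C/C1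
F4 | step 4 | 2-{3-[(4-methoxybenzyl)oxy]prop-1-en-2-yl}-4,4,5,5-tetramethyl-1,3,2-dioxaborolane | C=C(COCc1ccc(OC)cc1)B1OC(C)(C)C(C)(C)O1
F5 | step 4 | (4S)-4-{3-[(4-methoxybenzyl)oxy]prop-1-en-2-yl}dihydrofuran-2(3H)-one | C=C(COCc1ccc(OC)cc1)[C@@H]1CC(=O)OC1
F6 | step 4 | (3S)-3-(hydroxymethyl)-N-methoxy-4-{[(4-methoxybenzyl)oxy]methyl}-N-methylpent-4-enamide | C=C(COCc1ccc(OC)cc1)[C@H](CC(=O)N(C)OC)CO
F7 | step 4 | (3S)-3-(iodomethyl)-N-methoxy-4-{[(4-methoxybenzyl)oxy]methyl}-N-methylpent-4-enamide | C=C(COCc1ccc(OC)cc1)[C@H](CC(=O)N(C)OC)CI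
F8 | step 4 | (3S)-3-{[(4S,5S)-4,5-dicyclohexyl-1,3,2-dioxaborolan-2-yl]methyl}-N-methoxy-4-{[(4-methoxybenzyl)oxy]methyl}-N-methylpent-4-enamide | C=C(COCc1ccc(OC)cc1)[C@H](CC(=O)N(C)OC)CB1O[C@@H](C2CCCCC2)[C@H](C2CCCCC2)O1
F9 | step 9 | methyl (2E,5S)-2-bromo-5-{[(4S,5S)-4,5-dicyclohexyl-1,3,2-dioxaborolan-2-yl]methyl}-6-{[(4-methoxybenzyl)oxy]methyl}hepta-2,6-dienoate | C=C(COCc1ccc(OC)cc1)[C@H](C/C=C(/Br)C(=O)OC)CB1O[C@@H](C2CCCCC2)[C@H](C2CCCCC2)O1
F10 | step 9 | (2E,5S)-2-bromo-5-{[(4S,5S)-4,5-dicyclohexyl-1,3,2-dioxaborolan-2-yl]methyl}-6-{[(4-methoxybenzyl)oxy]methyl}hepta-2,6-dien-1-ol | C=C(COCc1ccc(OC)cc1)[C@H](C/C=C(/Br)CO)CB1O[C@@H](C2CCCCC2)[C@H](C2CCCCC2)O1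
F11 | step 9 | tert-butyldiphenylsilyl ether of F10 | C=C(COCc1ccc(OC)cc1)[C@H](C/C=C(/Br)CO[Si](c1ccccc1)(c1ccccc1)C(C)(C)C)CB1O[C@@H](C2CCCCC2)[C@H](C2CCCCC2)O1
F12 | step 9 | 9-(3,3-dimethoxypropyl)-9-borabicyclo[3.3.1]nonane | COC(CCB1C2CCCC1CCC2)OC
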